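Readings and results were computed on assumed constants; the scatter is artificial.

The chair opened the meeting on the flask, whose run so far is the south-east run, and tabled the following.

- south-east: left-handed substrate 20 mM; right-handed substrate 20 mM; solid reagent 24 mM; free catalyst 2.2 mM; the very flask that is asked about, followed so far
- flask: left-handed substrate 20 mM; solid reagent 24.0 mM; free catalyst 2.2 mM; right-handed substrate 20 mM; time 10 d

south-east run (percent of the left-handed substrate and right-handed substrate together charged)

| time / d | right-handed substrate / % | left-handed substrate / % | left-handed product / % |
|---|---|---|---|
| 0.417 | 44.7 | 43.8 | 4.5 |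
| 0.833 | 42.2 | 39.1 | 8.8 |
| 1.25 | 39.3 | 34.8 | 12.0 |
| 2.50 | 33.4 | 25.5 | 21.1 |
| 5.00 | 27.8 | 17.5 | 26.4 |

(scatter of a reading: 0.3 percentage points)

- free catalyst is single-handed; left-handed substrate and right-handed substrate are mirror images of each other, charged as a racemate, each of them at the stated concentration
- as a solid, counted per litre of solution: solid reagent
- the numbers in the tables scatter with a standard deviation of 0.3 percentage points
- at the start none of the solid reagent is in solution

- whether the excess of right-handed substrate over left-handed substrate among what is left of the two reaches 80% by 10 d (yes / no)
- the highest excess of right-handed substrate over left-handed substrate among what is left of the two up to 10 d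

The process chemist argued that solid reagent is the limiting reagent, since c(solid reagent) at 24.0 mM is less than the 40.0 mM of racemate. Taking one reagent per substrate, she divided c(solid reagent) charged by c(left-handed substrate) plus c(right-handed substrate) charged, obtained 60.0%, and called this share of the racemate the reagent ceiling.

The kineticist replied that the flask is close to the crossing at which control passes from turnover rate to reagent balance. The readings at 5.00 d show 54.7% of the racemate gone, so the room under the ceiling is 5.3 percentage points, far less than what has already gone.

The chair then asked for a limiting case, with that room going wholly to the left-handed substrate and, supposing the catalyst holds one substrate each, a further 5.50% of the racemate taken up as left-handed substrate on the catalyst. The kineticist reported that left-handed substrate then falls to 6.70% while right-handed substrate stays at 27.8%. The 34.5% remaining would carry an excess of 61.2%, less than the 80.0% wanted. The meeting's reckoning was therefore no, with the top expected between the 22.7% read at 5.00 d and that limiting case.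

The forecast says no, with a top of 27% (range 24.5% to 31%), holding that consumption “looks limited by the reagent”.

The flask gives no, with a top of 22.8%. At 10.0 d solid reagent stands at 0%, and left-handed product and right-handed product together reach 58.0%, less than the ceiling of 60.0%.

    free catalyst + left-handed substrate ⇌ catalyst intermediate A (K = 81.0 L mol⁻¹, k = 0.610 L mol⁻¹ s⁻¹)
    free catalyst + right-handed substrate ⇌ catalyst intermediate B (K = 130 L mol⁻¹, k = 0.0500 L mol⁻¹ s⁻¹)
    partner + catalyst intermediate A → free catalyst + left-handed product (k = 0.00660 L mol⁻¹ s⁻¹)
    partner + catalyst intermediate B → free catalyst + right-handed product (k = 0.00250 L mol⁻¹ s⁻¹)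
    left-handed product ⇌ right-handed product (k = 3.80 × 10⁻⁶ s⁻¹)
    solid reagent ⇌ partner, rate k6*(cs6 - [partner]) while solid is left; crystals form when [partner] > cs6 (solubility = 13.0 mM, k = 1.50 × 10⁻⁴ s⁻¹)
    partner + free catalyst → spent catalyst (k = 1.70 × 10⁻⁴ L mol⁻¹ s⁻¹)

In the neighbouring flask, with c(solid reagent) cut to 9.6 mM, the same division gives a ceiling of 24.0%. There, at 10.0 d, solid reagent stands at 0%, the two products together reach 23.6%, about equal to that ceiling, and the top excess is 6.06%.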